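**Remark on the chemistry:** the target has no stereocentre, and neither biaryl axis is stereogenic because rings A and E are symmetric about their axes, so no stereodescriptor is needed. The central ring is built from 2,6-difluoro-4-methoxybenzaldehyde instead of a fluoronitroarene; the reason is given in the retrosynthesis.

## Analysis of the target

The target (21) is a six-ring phlorotannin with sixteen free phenolic hydroxyls. Ring C is the hub: it carries aryl ether oxygens on the adjacent carbons C1, C2 and C3 and a hydroxyl on C5. Ring F (3,4,5-trihydroxyphenyl) sits on the C2 oxygen, rings B and D on the C1 and C3 oxygens, and each of these is joined through B1 (D1) to an outer phloroglucinol ring A (E) by a carbon–carbon bond. A mirror plane through C2, C5 and ring F makes the two arms identical, so both can be built at once. The free polyphenol is very electron-rich and oxidises readily, above all in base, so every oxygen should stay masked until the last step. The hard parts are the two biaryl bonds A1–B1 and E1–D1, each flanked by four ortho oxygens, and the crowded C2 oxygen between two aryloxy groups. The strategy rests on ring A (and E): its carbons A1–A6 with oxygens on A2, A4 and A6 are an isomer of a 4-methoxy-2-pyrone bearing a CH2 group at position 6 (CH2 = A1, pyrone C6 = A2, C5 = A3, C4 = A4, C3 = A5, lactone carbonyl = A6). The hindered biaryl bond can therefore be made as an ordinary aryl–CH2 bond, and the outer ring closed afterwards.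

## Retrosynthetic reasoning

**21 back to 20.** The twelve O–CH3 bonds are cut. Methyl ethers are the only masks that survive organolithium reagents, hot alkoxide, an aryne and a palladium coupling, and they fall in one Lewis acid operation. The four hydroxyls already free in 20 (A2, A6, E2, E6) need no separate treatment.

**20 back to 18.** Bonds A1–A6 and E1–E6 are cut, which unravels each outer ring into its isomeric 6-(arylmethyl)-4-methoxy-2-pyrone. Cutting inside ring A rather than at A1–B1 removes the tetra-ortho-substituted biaryl coupling from the plan. Forward, alkoxide must open each lactone to the keto ester stage 19 and the benzylic carbon must then acylate itself on the ester carbon. The step is an isomerisation, and the aromatic phenoxide is the thermodynamic sink.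

**18 back to 13 and 15.** The B1–CH2 and D1–CH2 bonds are cut. The aryl side is the nucleophile (dibromide 13 through the dilithio compound 16 and the zinc reagent 17), and the pyrone side is the activated bromide 15, made by side-chain bromination of 14. This polarity puts oxidative addition on the reactive sp3 C–Br bond and not on a hindered, electron-rich aryl bromide. The pyrones enter last, so they see none of the earlier conditions.

**13 back to 6 and 11.** The bond between the C2 oxygen and F1 is cut. Phenol 6 is flanked by two aryloxy groups and carries two aryl bromides, which rules out copper or palladium etherification. Aryne 12, released from silyl triflate 11, is a small and very reactive electrophile that needs no metal. The F3 methoxy group of 12 directs the phenoxide to F1, which gives the 3,4,5-trimethoxyphenyl ether. Triflate 11 traces back through 9 and 8 to 7.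

**6 back to 4.** The C2 oxygen is taken from a formyl group by aryl migration to oxygen (through formate 5). The formyl group thus does two jobs: it activates the two neighbouring positions for substitution and then becomes the hydroxyl in one operation. A nitro group in that position would activate more strongly, but its conversion to hydroxyl needs a reduction and a diazonium salt flanked by two electron-rich aryloxy rings, which invites cyclisation onto those rings and azo coupling.

**4 back to 2 and 3.** The C1–O and C3–O bonds are cut; two equivalents of phenol 2 displace the two fluorides of 3. Phenol 2 comes from 1 by bromination. The bromine is placed before the ethers are made because a later bromination could not tell rings B and D from ring F.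

## Alternatives that were turned down

**Alternative 1:** cyclobutenone ring expansion to build ring B onto ring A.
- Disconnection: ring B is grown from a four-membered ring that already carries ring A. The racemic cyclobutenone A2 has the ring A aryl group on its alpha carbon (introduced by adding an aryllithium to a squaric ester) and a 1-methoxyvinyl group plus an acetal-protected oxygen on C4.
- Key step: heating A2 opens the four-membered ring to a dienylketene; six-electron closure between the ketene carbon (B2) and the vinyl terminus (B3), then tautomerisation, gives biaryl phenol A1.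
- For: the congested A1–B1 bond is made by a carbonyl addition, never by a coupling. Ring B emerges fully substituted with B2 free and B5 separately masked. The thermal cascade is dependable, and on certainty of the biaryl construction this alternative is stronger than the pyrone re-closure.
- Against: it delivers only the arm. B2 must still be methylated and B5 unmasked, and the resulting biaryl phenol, more hindered and more valuable than 2, must then go through the double substitution, the formyl-to-hydroxyl change and the ring F arylation. The arm needs two different organolithium additions to the squarate with regiocontrol, and the route comes out several steps longer.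
- Comparison: the chosen strategy accepts a less certain ring closure in exchange for a core built from simple monoaryl phenols, both outer rings formed in one late step from a cheap pyrone, and a shorter sequence.

**Alternative 2:** a dichloroquinone as ring C.
- Disconnection: the C1–O and C3–O bonds of ring C, made on 2,6-dichloro-1,4-benzoquinone A5.
- Key step: two equivalents of the phenoxide of biaryl phenol A4 add to the chlorine-bearing carbons of A5 and expel chloride to give the bis(biaryloxy)quinone A3.
- For: the quinone brings both the C2 and C5 oxygens; after reduction the hindered C2 hydroxyl and the open C5 hydroxyl differ enough for selective methylation. For the core alone this is as short as the chosen sequence and milder. With no aryl bromide present, ring F could even be attached by copper catalysis.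
- Against: it presupposes A4, so the tetra-ortho-oxygenated biaryl bond must be made beforehand by the kind of hindered coupling the chosen strategy avoids. Electron-rich phenoxides can also reduce the quinone by electron transfer or add at its unsubstituted positions.
- Comparison: it is an equal or better way to make ring C's ethers, but it leaves the hardest bond of the molecule unsolved, which is what the pyrone rearrangement addresses.

**Alternative 3:** Danheiser benzannulation to build ring F on the C2 oxygen.
- Disconnection: bonds F2–F3 and F1–F6 of ring F.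
- Key step: the ethynyl ether A7 of the hindered C2 phenol is heated with racemic 3,4-dimethoxycyclobut-2-enone A8. The derived vinylketene adds to the alkyne, and the new cyclobutenone opens and recloses to give A6, with a free F3 hydroxyl meta to the ether oxygen.
- For: the crowded C2 oxygen is bonded to a slim sp carbon instead of being arylated, and the polarity of the ynol ether fixes the regiochemistry. On insensitivity to hindrance at C2–O it is stronger than aryne capture.
- Against: A7 already contains both biaryl bonds, so these must be solved elsewhere. Aryl ethynyl ethers are made through dichlorovinyl ethers with strong base and are labile, and A8 needs its own synthesis. The alternative spends its key step on a bond that aryne capture forms in one step.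
- Comparison: the chosen route installs ring F in one operation and puts its risk into the biaryl problem, which this alternative leaves open.

Key step: step 10

## Route

Step 1
Reactants: 1 2,4,6-trimethoxyphenol
Product: 2 3-bromo-2,4,6-trimethoxyphenol
Conditions: NBS (1.0 equiv), CH2Cl2, −78 °C to 0 °C, dark
Reagents that add atoms: N-bromosuccinimide, O=C1CCC(=O)N1Br
Why: Electrophilic aromatic bromination; the two open positions are equivalent and each is activated by two ortho and one para methoxy group, so one equivalent at low temperature should give the monobromide, and the anhydrous medium disfavours oxidation of the phenol to a quinone.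

Step 2
Reactants: 2 3-bromo-2,4,6-trimethoxyphenol (2.2 equiv); 3 2,6-difluoro-4-methoxybenzaldehyde
Product: 4 2,6-bis(3-bromo-2,4,6-trimethoxyphenoxy)-4-methoxybenzaldehyde
Conditions: Cs2CO3, DMSO, 110 °C, N2
Reagents that add atoms: none
Why: Twofold nucleophilic aromatic substitution by addition–elimination; each fluoride is ortho to the formyl group, which takes up the charge of the Meisenheimer intermediate, fluoride is the best leaving group for this mechanism, and the aryl bromides are inert without a metal catalyst.

Step 3
Reactants: 4 2,6-bis(3-bromo-2,4,6-trimethoxyphenoxy)-4-methoxybenzaldehyde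
Product: 6 2,6-bis(3-bromo-2,4,6-trimethoxyphenoxy)-4-methoxyphenol, via aryl formate 5 (not isolated)
Conditions: mCPBA, CH2Cl2, 0 °C to rt; aqueous NaHCO3 wash; then K2CO3 (0.2 equiv), MeOH, rt
Reagents that add atoms: meta-chloroperbenzoic acid, O=C(OO)c1cccc(Cl)c1
Why: Baeyer–Villiger oxidation of an electron-rich benzaldehyde (Dakin-type); in the Criegee adduct the aryl group, with two ortho aryloxy donors and a para methoxy donor, migrates in preference to hydride, and the formate is then cleaved by methanolysis.

Step 4
Reactants: 7 3,4,5-trimethoxyphenol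
Product: 8 2-bromo-3,4,5-trimethoxyphenol
Conditions: NBS (1.0 equiv), CH2Cl2, −78 °C to rt
Reagents that add atoms: N-bromosuccinimide, O=C1CCC(=O)N1Br
Why: Electrophilic aromatic bromination at one of the two equivalent positions ortho to the hydroxyl, each also ortho and para to methoxy groups; one equivalent should stop at the monobromide.

Step 5
Reactants: 8 2-bromo-3,4,5-trimethoxyphenol
Product: 9 (2-bromo-3,4,5-trimethoxyphenoxy)trimethylsilane
Conditions: (Me3Si)2NH, THF, 70 °C; evaporation
Reagents that add atoms: hexamethyldisilazane, C[Si](C)(C)N[Si](C)(C)C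
Why: O-silylation of a phenol with a silazane; ammonia is the only by-product, so the silyl ether can be used after evaporation.

Step 6
Reactants: 9 (2-bromo-3,4,5-trimethoxyphenoxy)trimethylsilane
Product: 11 3,4,5-trimethoxy-2-(trimethylsilyl)phenyl trifluoromethanesulfonate, via lithium silylphenoxide 10 (not isolated)
Conditions: n-BuLi, THF, −78 °C; then Tf2O, −78 °C to rt
Reagents that add atoms: trifluoromethanesulfonic anhydride, O=S(=O)(OS(=O)(=O)C(F)(F)F)C(F)(F)F
Why: Bromine–lithium exchange followed by anionic 1,3 oxygen-to-carbon silyl migration (retro-Brook rearrangement) gives the lithium 2-silylphenoxide, which is triflated on oxygen; this is the standard entry to ortho-silylaryl triflates.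

Step 7
Reactants: 6 2,6-bis(3-bromo-2,4,6-trimethoxyphenoxy)-4-methoxyphenol; 11 3,4,5-trimethoxy-2-(trimethylsilyl)phenyl trifluoromethanesulfonate (1.5 equiv)
Product: 13 1,3-bis(3-bromo-2,4,6-trimethoxyphenoxy)-5-methoxy-2-(3,4,5-trimethoxyphenoxy)benzene, via 3,4,5-trimethoxybenzyne 12 (not isolated)
Conditions: CsF, MeCN, rt to 40 °C
Reagents that add atoms: none
Why: Fluoride-induced 1,2-elimination of the silyl triflate gives the aryne, and the phenoxide of 6 adds to it (aryne O-arylation of a phenol); attack falls on F1, remote from the F3 methoxy group, because that group distorts the aryne and stabilises the carbanion developing at F2, which is then protonated. No transition metal is present, so the aryl bromides are untouched.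

Step 8
Reactants: 14 4-methoxy-6-methyl-2-pyrone
Product: 15 6-(bromomethyl)-4-methoxy-2-pyrone
Conditions: NBS, (PhCO2)2 (cat.), CCl4, reflux
Reagents that add atoms: N-bromosuccinimide, O=C1CCC(=O)N1Br
Why: Wohl–Ziegler radical bromination; the radical at the 6-methyl group is allylic to the pyrone diene, and non-polar radical conditions favour the side chain over ionic bromination at C3.

Step 9
Reactants: 13 1,3-bis(3-bromo-2,4,6-trimethoxyphenoxy)-5-methoxy-2-(3,4,5-trimethoxyphenoxy)benzene; 15 6-(bromomethyl)-4-methoxy-2-pyrone (2.4 equiv)
Product: 18 1,3-bis[2,4,6-trimethoxy-3-(4-methoxy-2-oxo-2H-pyran-6-ylmethyl)phenoxy]-5-methoxy-2-(3,4,5-trimethoxyphenoxy)benzene, via dilithio compound 16 (not isolated), via bis(arylzinc chloride) 17 (not isolated)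
Conditions: n-BuLi (2.2 equiv), THF, −78 °C; ZnCl2, −78 °C to rt; then 15, Pd2(dba)3 (cat.), SPhos (cat.), THF, rt to 50 °C
Reagents that add atoms: none
Why: Twofold bromine–lithium exchange and transmetallation to zinc give an aryl nucleophile that tolerates the lactone; Negishi coupling then proceeds by oxidative addition of zerovalent palladium into the activated C–Br bond of 15, transmetallation and reductive elimination, with a bulky biarylphosphine chosen because each aryl group has two ortho methoxy groups.

Step 10
Reactants: 18 1,3-bis[2,4,6-trimethoxy-3-(4-methoxy-2-oxo-2H-pyran-6-ylmethyl)phenoxy]-5-methoxy-2-(3,4,5-trimethoxyphenoxy)benzene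
Product: 20 1,3-bis[3-(2,6-dihydroxy-4-methoxyphenyl)-2,4,6-trimethoxyphenoxy]-5-methoxy-2-(3,4,5-trimethoxyphenoxy)benzene, via ring-opened bis(keto ester) 19 (not isolated)
Conditions: NaOMe (excess), degassed MeOH/THF, 65 °C, Ar; then aqueous HCl
Reagents that add atoms: none
Why: Methoxide adds to the lactone carbonyl (A6, E6) of each pyrone and the ring opens to the enolate of a methyl (E)-3-methoxy-5-oxohex-2-enoate (19), in which the benzylic CH2 (A1, E1) lies between the ketone and ring B or D. Reversible enolisation towards A1 and attack of that carbon on the ester carbonyl A6 is an intramolecular Claisen condensation; loss of methoxide gives a 2-aryl-5-methoxycyclohexenedione that tautomerises to the 5-methoxyresorcinol, and its deprotonation to the resorcinolate makes the sequence irreversible. The closest known reaction type is the base-induced conversion of 6-alkyl-4-alkoxy-2-pyrones and of 3,5-dioxohexanoates into phloroglucinol derivatives. Rings A and E each close in a 6-(enolendo)-exo-trig mode, forming bonds A1–A6 and E1–E6. No stereocentre is created. The step needs C-acylation at A1 to win over re-closure on oxygen and over the other alpha carbon: O-acylation only regenerates the pyrone and is reversible, and attack from A3 would give a four-membered ring. The cis geometry of the A4–A5 double bond, inherited from the pyrone, holds A1 and A6 within bonding distance. The aryl methyl ethers and diaryl ethers of the core are inert to methoxide, and the overall change is an isomerisation.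

Step 11
Reactants: 20 1,3-bis[3-(2,6-dihydroxy-4-methoxyphenyl)-2,4,6-trimethoxyphenoxy]-5-methoxy-2-(3,4,5-trimethoxyphenoxy)benzene
Product: 21 3,5-bis[2,4,6-trihydroxy-3-(2,4,6-trihydroxyphenyl)phenoxy]-4-(3,4,5-trihydroxyphenoxy)phenol (CNP0279880.0)
Conditions: BBr3 (large excess), CH2Cl2, −78 °C to rt, Ar; then MeOH, H2O
Reagents that add atoms: none
Why: Lewis acid-mediated cleavage of aryl methyl ethers; boron coordinates each methoxy oxygen and bromide removes the methyl group by SN2, while diaryl ether and biaryl bonds have no such pathway, and exclusion of air protects the polyphenol.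

## Compound list

1 | 2,4,6-trimethoxyphenol | COc1cc(OC)c(O)c(OC)c1 | starting material
2 | 3-bromo-2,4,6-trimethoxyphenol | COc1cc(OC)c(Br)c(OC)c1O | intermediate
3 | 2,6-difluoro-4-methoxybenzaldehyde | COc1cc(F)c(C=O)c(F)c1 | starting material
4 | 2,6-bis(3-bromo-2,4,6-trimethoxyphenoxy)-4-methoxybenzaldehyde | COc1cc(Oc2c(OC)cc(OC)c(Br)c2OC)c(C=O)c(Oc2c(OC)cc(OC)c(Br)c2OC)c1 | intermediate
5 | 2,6-bis(3-bromo-2,4,6-trimethoxyphenoxy)-4-methoxyphenyl formate | COc1cc(Oc2c(OC)cc(OC)c(Br)c2OC)c(OC=O)c(Oc2c(OC)cc(OC)c(Br)c2OC)c1 | intermediate
6 | 2,6-bis(3-bromo-2,4,6-trimethoxyphenoxy)-4-methoxyphenol | COc1cc(Oc2c(OC)cc(OC)c(Br)c2OC)c(O)c(Oc2c(OC)cc(OC)c(Br)c2OC)c1 | intermediate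
7 | 3,4,5-trimethoxyphenol | COc1cc(O)cc(OC)c1OC | starting material
8 | 2-bromo-3,4,5-trimethoxyphenol | COc1cc(O)c(Br)c(OC)c1OC | intermediate
9 | (2-bromo-3,4,5-trimethoxyphenoxy)trimethylsilane | COc1cc(O[Si](C)(C)C)c(Br)c(OC)c1OC | intermediate
10 | lithium 3,4,5-trimethoxy-2-(trimethylsilyl)phenoxide | [Li]Oc1cc(OC)c(OC)c(OC)c1[Si](C)(C)C | intermediate
11 | 3,4,5-trimethoxy-2-(trimethylsilyl)phenyl trifluoromethanesulfonate | COc1cc(OS(=O)(=O)C(F)(F)F)c([Si](C)(C)C)c(OC)c1OC | intermediate
12 | 3,4,5-trimethoxybenzyne (1,2-didehydro-3,4,5-trimethoxybenzene) | COC1=CC#CC(OC)=C1OC | intermediate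
13 | 1,3-bis(3-bromo-2,4,6-trimethoxyphenoxy)-5-methoxy-2-(3,4,5-trimethoxyphenoxy)benzene | COc1cc(Oc2c(OC)cc(OC)c(Br)c2OC)c(Oc2cc(OC)c(OC)c(OC)c2)c(Oc2c(OC)cc(OC)c(Br)c2OC)c1 | intermediate
14 | 4-methoxy-6-methyl-2-pyrone | COc1cc(C)oc(=O)c1 | starting material
15 | 6-(bromomethyl)-4-methoxy-2-pyrone | COc1cc(CBr)oc(=O)c1 | intermediate
16 | dilithio compound: 13 with lithium in place of each bromine | COc1cc(Oc2c(OC)cc(OC)c([Li])c2OC)c(Oc2cc(OC)c(OC)c(OC)c2)c(Oc2c(OC)cc(OC)c([Li])c2OC)c1 | intermediate
17 | bis(arylzinc chloride): 13 with ZnCl in place of each bromine | COc1cc(Oc2c(OC)cc(OC)c([Zn]Cl)c2OC)c(Oc2cc(OC)c(OC)c(OC)c2)c(Oc2c(OC)cc(OC)c([Zn]Cl)c2OC)c1 | intermediate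
18 | 1,3-bis[2,4,6-trimethoxy-3-(4-methoxy-2-oxo-2H-pyran-6-ylmethyl)phenoxy]-5-methoxy-2-(3,4,5-trimethoxyphenoxy)benzene | COc1cc(Oc2c(OC)cc(OC)c(Cc3cc(OC)cc(=O)o3)c2OC)c(Oc2cc(OC)c(OC)c(OC)c2)c(Oc2c(OC)cc(OC)c(Cc3cc(OC)cc(=O)o3)c2OC)c1 | intermediate
19 | ring-opened bis(keto ester): each arm is a methyl (2E)-6-aryl-3-methoxy-5-oxohex-2-enoate | COc1cc(Oc2c(OC)cc(OC)c(CC(=O)C/C(OC)=C\C(=O)OC)c2OC)c(Oc2cc(OC)c(OC)c(OC)c2)c(Oc2c(OC)cc(OC)c(CC(=O)C/C(OC)=C\C(=O)OC)c2OC)c1 | intermediate
20 | 1,3-bis[3-(2,6-dihydroxy-4-methoxyphenyl)-2,4,6-trimethoxyphenoxy]-5-methoxy-2-(3,4,5-trimethoxyphenoxy)benzene (dodecamethyl ether of the target) | COc1cc(Oc2c(OC)cc(OC)c(-c3c(O)cc(OC)cc3O)c2OC)c(Oc2cc(OC)c(OC)c(OC)c2)c(Oc2c(OC)cc(OC)c(-c3c(O)cc(OC)cc3O)c2OC)c1 | intermediate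
21 | 3,5-bis[2,4,6-trihydroxy-3-(2,4,6-trihydroxyphenyl)phenoxy]-4-(3,4,5-trihydroxyphenoxy)phenol (CNP0279880.0) | Oc1cc(O)c(-c2c(O)cc(O)c(Oc3cc(O)cc(Oc4c(O)cc(O)c(-c5c(O)cc(O)cc5O)c4O)c3Oc3cc(O)c(O)c(O)c3)c2O)c(O)c1 | target

## Step count and least certain steps

Total step count: 11. Longest linear sequence: 7 steps (steps 1, 2, 3, 7, 9, 10, 11; the branch through steps 4, 5, 6 is equally long).

**Step 10 (key step).** The benzylic carbon sits between two ortho methoxy groups and may attack the ester only slowly. Methoxide could then cleave the ring-opened 5-oxo ester at the ketone (retro-Claisen loss of the side chain), or the chain could simply re-close to the pyrone, and the reaction could stall with only one end converted. Fallback: starting from 13, both biaryl bonds are made directly by a twofold Negishi coupling with 2,4,6-trimethoxyphenylzinc chloride F1 (from 1,3,5-trimethoxybenzene with n-BuLi, then ZnCl2), using Pd2(dba)3 and SPhos in THF/NMP at 70 °C, a known if demanding coupling type for tetra-ortho-substituted biaryls. This should give the hexadecamethyl ether of the target F2, which is demethylated with BBr3 as in step 11 and so returns to the route at 21.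

**Step 9.** Transmetallation of the di-ortho-methoxy arylzinc onto the pyronylmethyl palladium intermediate may be slow, which would allow reductive dimerisation of 15 or protonation of the arylzinc at one or both ends. Fallback: starting from 13, the dilithio compound 16 is added at −78 °C to 4-methoxy-2-oxo-2H-pyran-6-carbaldehyde F3 (from 14 by SeO2 oxidation) to give the bis-carbinol F4 as a mixture of diastereomers. Ionic deoxygenation with Et3SiH and CF3CO2H, which the 2,4,6-trioxygenated benzylic cation favours, returns to the route at 18.

**Step 2.** After the first substitution the ring carries two donors, so the second displacement may stall, and long heating of an aldehyde with a hindered phenoxide may erode the formyl group. Fallback: starting from 2, the same twofold substitution is run on the more strongly activated 3,5-difluoro-4-nitroanisole to give the nitro diaryl ether F5. Reduction with Fe and NH4Cl gives the aniline F6, and diazotisation (NaNO2, H2SO4) to the diazonium salt F7 followed by hydroxylation with Cu(NO3)2 and Cu2O in water returns to the route at 6. This path is longer and carries the diazonium liabilities named in the retrosynthesis.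

**Step 7.** The phenoxide of 6 is shielded by two aryloxy groups and may capture the aryne slowly, so the aryne could be consumed by self-reaction or by solvent. Fallback: starting from 6, the phenoxide (KOt-Bu, THF) is arylated without a metal by the symmetric salt bis(3,4,5-trimethoxyphenyl)iodonium tetrafluoroborate F8 (from 5-iodo-1,2,3-trimethoxybenzene, mCPBA, BF3·OEt2 and 3,4,5-trimethoxyphenylboronic acid), through ligand coupling at iodine, returning to the route at 13.

**Step 11.** Twelve ethers must all fall; incomplete cleavage at the hindered methoxy groups, air oxidation during isolation, or acid-promoted cyclodehydration of the 2,2'-dihydroxybiaryl units would give mixtures that are hard to separate as free polyphenols. Fallback: starting from 20, the crude product of the BBr3 reaction is acetylated (Ac2O, pyridine) to the hexadecaacetate F9, which can be purified on silica; methanolysis with HCl in degassed MeOH under argon returns to the route at 21.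

**Step 1.** The very electron-rich phenol may be oxidised to a quinone or brominated twice instead of once. Fallback: commercially available 2,4,6-trimethoxybenzaldehyde is brominated with NBS to 3-bromo-2,4,6-trimethoxybenzaldehyde F10, which cannot be oxidised in that way. Baeyer–Villiger oxidation with mCPBA to the formate F11 and methanolysis (K2CO3, MeOH) returns to the route at 2.

## Further compounds

F1 | step 10 | 2,4,6-trimethoxyphenylzinc chloride | COc1cc(OC)c([Zn]Cl)c(OC)c1
F2 | step 10 | hexadecamethyl ether of the target | COc1cc(OC)c(-c2c(OC)cc(OC)c(Oc3cc(OC)cc(Oc4c(OC)cc(OC)c(-c5c(OC)cc(OC)cc5OC)c4OC)c3Oc3cc(OC)c(OC)c(OC)c3)c2OC)c(OC)c1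
F3 | step 9 | 4-methoxy-2-oxo-2H-pyran-6-carbaldehyde | COc1cc(C=O)oc(=O)c1
F4 | step 9 | bis-carbinol: 18 with CH(OH) in place of each CH2 link, mixture of diastereomers | COc1cc(Oc2c(OC)cc(OC)c(C(O)c3cc(OC)cc(=O)o3)c2OC)c(Oc2cc(OC)c(OC)c(OC)c2)c(Oc2c(OC)cc(OC)c(C(O)c3cc(OC)cc(=O)o3)c2OC)c1
F5 | step 2 | 1,3-bis(3-bromo-2,4,6-trimethoxyphenoxy)-5-methoxy-2-nitrobenzene | COc1cc(Oc2c(OC)cc(OC)c(Br)c2OC)c([N+](=O)[O-])c(Oc2c(OC)cc(OC)c(Br)c2OC)c1
F6 | step 2 | 2,6-bis(3-bromo-2,4,6-trimethoxyphenoxy)-4-methoxyaniline | COc1cc(Oc2c(OC)cc(OC)c(Br)c2OC)c(N)c(Oc2c(OC)cc(OC)c(Br)c2OC)c1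
F7 | step 2 | 2,6-bis(3-bromo-2,4,6-trimethoxyphenoxy)-4-methoxybenzenediazonium hydrogensulfate | COc1cc(Oc2c(OC)cc(OC)c(Br)c2OC)c([N+]#N)c(Oc2c(OC)cc(OC)c(Br)c2OC)c1.OS(=O)(=O)[O-]
F8 | step 7 | bis(3,4,5-trimethoxyphenyl)iodonium tetrafluoroborate | COc1cc([I+]c2cc(OC)c(OC)c(OC)c2)cc(OC)c1OC.F[B-](F)(F)F
F9 | step 11 | hexadecaacetate of the target | CC(=O)Oc1cc(OC(C)=O)c(-c2c(OC(C)=O)cc(OC(C)=O)c(Oc3cc(OC(C)=O)cc(Oc4c(OC(C)=O)cc(OC(C)=O)c(-c5c(OC(C)=O)cc(OC(C)=O)cc5OC(C)=O)c4OC(C)=O)c3Oc3cc(OC(C)=O)c(OC(C)=O)c(OC(C)=O)c3)c2OC(C)=O)c(OC(C)=O)c1
F10 | step 1 | 3-bromo-2,4,6-trimethoxybenzaldehyde | COc1cc(OC)c(Br)c(OC)c1C=O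
F11 | step 1 | 3-bromo-2,4,6-trimethoxyphenyl formate | COc1cc(OC)c(Br)c(OC)c1OC=O
A1 | alternative 1 | 5-(methoxymethoxy)-4,6-dimethoxy-2-(2,4,6-trimethoxyphenyl)phenol (biaryl with free B2 hydroxyl) | COCOc1c(OC)cc(O)c(-c2c(OC)cc(OC)cc2OC)c1OC
A2 | alternative 1 | racemic 3-methoxy-4-(methoxymethoxy)-4-(1-methoxyvinyl)-2-(2,4,6-trimethoxyphenyl)cyclobut-2-enone | C=C(OC)C1(OCOC)C(OC)=C(c2c(OC)cc(OC)cc2OC)C1=O
A3 | alternative 2 | 2,6-bis[2,4,6-trimethoxy-3-(2,4,6-trimethoxyphenyl)phenoxy]-1,4-benzoquinone | O=C1C=C(Oc2c(OC)cc(OC)c(-c3c(OC)cc(OC)cc3OC)c2OC)C(=O)C(Oc2c(OC)cc(OC)c(-c3c(OC)cc(OC)cc3OC)c2OC)=C1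
A4 | alternative 2 | 2,4,6-trimethoxy-3-(2,4,6-trimethoxyphenyl)phenol | COc1cc(OC)c(-c2c(OC)cc(OC)c(O)c2OC)c(OC)c1
A5 | alternative 2 | 2,6-dichloro-1,4-benzoquinone | O=C1C=C(Cl)C(=O)C(Cl)=C1
A6 | alternative 3 | pentadecamethyl ether of the target with free F3 hydroxyl | COc1cc(Oc2c(Oc3c(OC)cc(OC)c(-c4c(OC)cc(OC)cc4OC)c3OC)cc(OC)cc2Oc2c(OC)cc(OC)c(-c3c(OC)cc(OC)cc3OC)c2OC)cc(O)c1OC
A7 | alternative 3 | ethynyl ether of the C2 phenol: 2-(ethynyloxy)-5-methoxy-1,3-bis[2,4,6-trimethoxy-3-(2,4,6-trimethoxyphenyl)phenoxy]benzene | COc1cc(Oc2c(OC)cc(OC)c(-c3c(OC)cc(OC)cc3OC)c2OC)c(OC#C)c(Oc2c(OC)cc(OC)c(-c3c(OC)cc(OC)cc3OC)c2OC)c1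
A8 | alternative 3 | racemic 3,4-dimethoxycyclobut-2-enone | COC1C(=O)C=C1OC
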